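**Easy start.** Flasks of L and Z wait, and violet has already run, so I begin by reading its last point.

| setting | violet | theta | delta | gamma | beta | alpha |
|---|---|---|---|---|---|---|
| L | 0.026 M | 0.024 M | 0.015 M | 0.024 M | 0.024 M | 0.080 M |
| Z | 1.05 equiv | 0.260 equiv | 0.700 equiv | 3.20 equiv | 1.05 equiv | 1.60 equiv |
| remark | run made earlier |  |  |  |  |  |
| time |  | 5.0 min | 5.0 min | 5.0 min | 5.0 min | 5.0 min |

- violet (time / s: E / %): 10.0: 3.9; 12.0: 6.8; 20.0: 10.0; 30.0: 16.1; 50.0: 21.0; 60.0: 23.2

(each reading ± 1 percentage point)

- the analysis behind the earlier runs scatters by 1 percentage point, standard deviation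

- all flasks from highest to lowest amount of E, in percent of the L charged, at 5.0 min (theta / delta / gamma / beta / alpha)
- the same order at 1.0 min (theta / delta / gamma / beta / alpha)
- the amount of E, in percent of the L charged of the flask you put first, at 5.0 min
- the amount of E, in percent of the L charged of the flask you put last, at 5.0 min

**Rate constant.** In violet, L and Z start nearly equal, so the ratio of E to L left grows in step with time and with the charged [L]. At 60.0 s, E stands at 23.2%, which gives k of about 11.6 M⁻¹ min⁻¹, a reading with the run's scatter.

**The clock.** In gamma, Z is in excess, so I treat L as pseudo-first-order. I call one over k[Z] the L clock: the lifetime of L at that [Z]. With [Z] held at its charge, gamma's L clock is 1.12 min, so 5.0 min gives E of 98.8%. Alpha's clock is 0.672 min, shorter than gamma's, which gives 99.9%.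

**Weak link.** Holding [Z] at its charge is the flaw. Gamma's first answer has nearly all of L reacted, so, assuming one Z per E, about one equivalent of Z goes. I put that back and use the final [Z]. Gamma's clock becomes 1.63 min, with E at 95.3%. Alpha's becomes 1.79 min, now longer than gamma's, with E at 93.8%. Gamma and alpha now each have two estimates, one from the charged [Z] and one from the final [Z], and the two pairs overlap, so I leave the top place open.

**The forecast.** It commits where I do not: alpha > gamma > beta > delta > theta at 5.0 min and alpha > gamma > beta > delta > theta at 1.0 min, with top 97.8% (94% to 99.5%) and low 18.7% (15% to 23%). Its words are: “Alpha and gamma are close at 5 min, but alpha stays ahead across plausible k.”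

**The flask.** The order at 5.0 min is gamma > alpha > beta > delta > theta, with gamma at 94.7%, alpha at 81.0% and theta at 14.9%. At 1.0 min it is alpha > gamma > beta > delta > theta.

    L + Z → J + E (k = 14.0 M⁻¹ min⁻¹)
    Z + J ⇌ X, settled at all times (K = 1100 M⁻¹)

**Parked Z.** Each E also makes J, which can hold a further Z as X. Without that parking gamma reaches 98.3% instead of 94.7% and the order turns, with the length of the run acting alongside it. Putting the free Z back into the clock, with my violet k, shows the swap. At 5.00 min gamma keeps 42% of its Z unbound, a clock of 2.69 min. Alpha keeps 5.0% unbound, a clock of 13.4 min, longer than gamma's. A neighbour of gamma with 0.800 equiv of Z keeps 14% unbound, a clock of 31.7 min, and stands at 39.3% E.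

The data were generated by integration for substances that don't exist, and the scatter is random.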